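A direct plan would make the 3(2H)-furanone first (cyclisation of an α'-hydroxy ynone), attach a 3-(bromomethyl)butenolide, and close the ten-membered ring between C7 and C8 by a chromium-mediated allylation of the seco aldehyde A1.
It would then reduce the exocyclic methylene of the 8α-alcohol A2 to A3 and end with a Mitsunobu esterification with angelic acid.
Its weakest step would be the ring-closing allylation: C7 and C8 would be set while a strained ring forms, guided only by the ring conformation, and C8 would come out in the wrong sense.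
The second would be the Mitsunobu inversion at the hindered C8 carbinol of A3: the last step on the most precious material, needed only to repair the ring closure, and prone to elimination and to tiglate formation.
The third would be the conjugate reduction of A2, where C11 rests on the face of an enolate protonation, together with four auxiliary-based steps spent on a five-carbon hydroxy acid.

**Plan of the new route**
Cuts: C2–C3 and C3–C4 together (C3 becomes carbon monoxide), then O–C3 of the furanone, the C8 ester, the lactone C–O bond, C6–C7 (aldol) and C7–C8 (acylation of a zinc homoenolate).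
Feature used: in the furanone (ring A: O–C10–C1(=O)–C2=C3) C3 is a carbonyl-level carbon between the alkenyl carbon C4 and C2, and ring A is the cyclised hydrate of the 4-hydroxy-2-ynone C10(O)–C1≡C2–C3(=O). A C10 ethynyl carbinol, a Z-alkenyl iodide at C4 and CO are therefore enough.
Ring order: lactone first, ten-membered carbocycle second (key step), furanone last; no intermediate other than the target holds the bridged core.
All five stereocentres are set before any ring larger than the lactone exists: C10 by Sharpless epoxidation, C11 from a commercial bromo ester, C6/C7 by a syn aldol, C8 by hydroxyl-directed anti reduction.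
Hence no ring closure sets a stereocentre, C8 is made in the right sense and needs no inversion, the angelate is in place before the ring is closed, and there is no methylene lactone to reduce.

Key step: step 11

Remark: germacrane numbering (C1–C15) is used for positions in all intermediates.
Assumption: in step 8 the isopinocampheyl ligands derived from (+)-α-pinene are taken to give the required syn adduct 16; if the opposite sense is found, the enantiomeric boron reagent is used in the same way.

Step 1
Reactants: 1 (2E)-3-methylpent-2-en-4-yn-1-ol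
Product: 2 [(2S,3S)-3-ethynyl-3-methyloxiran-2-yl]methanol
Conditions: Ti(OiPr)4 (10 mol%), L-(+)-diethyl tartrate (12 mol%), tBuOOH, 4 Å sieves, CH2Cl2, −20 °C
Reagents that add atoms: tert-butyl hydroperoxide CC(C)(C)OO
Why: Sharpless asymmetric epoxidation; the L-(+)-tartrate complex should deliver oxygen to the face of the E-allylic alcohol that gives the (2S,3S)-epoxide, which fixes the quaternary carbon that becomes C10.

Step 2
Reactants: 2 [(2S,3S)-3-ethynyl-3-methyloxiran-2-yl]methanol
Product: 3 (3R)-3-methylpent-4-yne-1,3-diol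
Conditions: Red-Al [NaAlH2(OCH2CH2OMe)2], THF, −20 → 0 °C; aq. Rochelle salt
Reagents that add atoms: none
Why: Hydroxyl-directed hydride opening of a 2,3-epoxy alcohol: the primary alkoxyaluminate delivers hydride to the adjacent epoxide carbon, the tertiary C–O bond stays, so the 1,3-diol keeps the configuration of the quaternary carbon; the low temperature should spare the alkyne.

Step 3
Reactants: 3 (3R)-3-methylpent-4-yne-1,3-diol
Product: 4 (3R)-3-hydroxy-3-methylpent-4-ynoic acid
Conditions: TEMPO (20 mol%), PhI(OAc)2 (2.2 equiv), MeCN/H2O (1:1), rt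
Reagents that add atoms: water O
Why: Oxoammonium (TEMPO) oxidation of the primary alcohol through the aldehyde hydrate to the acid; the tertiary alcohol and the alkyne should not be oxidised.

Step 4
Reactants: 4 (3R)-3-hydroxy-3-methylpent-4-ynoic acid
Product: 6 (3R)-3-methyl-3-(triethylsilyloxy)pent-4-ynoic acid, via silyl ester 5 (not isolated)
Conditions: Et3SiOTf (2.3 equiv), 2,6-lutidine, CH2Cl2, −78 → 0 °C; then MeOH/H2O, rt
Reagents that add atoms: triethylsilyl trifluoromethanesulfonate CC[Si](CC)(CC)OS(=O)(=O)C(F)(F)F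
Why: Silylation of the hindered tertiary hydroxyl with the silyl triflate; the silyl ester formed beside it is hydrolysed in aqueous methanol, and the ether later keeps this hydroxyl from directing the reduction in step 9.

Step 5
Reactants: 6 (3R)-3-methyl-3-(triethylsilyloxy)pent-4-ynoic acid; 7 methyl (2R)-3-bromo-2-methylpropanoate
Product: 10 methyl (2S,6R)-2,6-dimethyl-4-oxo-6-(triethylsilyloxy)oct-7-ynoate, via acid chloride 8 (not isolated), via alkylzinc bromide 9 (not isolated)
Conditions: 6, 1-chloro-N,N,2-trimethylprop-1-en-1-amine, CH2Cl2, 0 °C → rt; 7, Zn dust, LiCl, THF, 40 °C; the two solutions combined with Pd(PPh3)4 (5 mol%), THF, 0 °C → rt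
Reagents that add atoms: none
Why: Negishi-type acylation of a zinc homoenolate with an acid chloride under zerovalent palladium catalysis forms the C7–C8 bond; neither stereocentre (C10, C11) is touched, and the descriptor at C11 changes from R to S only because the CH2 group loses CIP priority.

Step 6
Reactants: 11 but-2-yn-1-ol
Product: 13 (2Z)-3-iodobut-2-en-1-ol, via alkenylaluminate 12 (not isolated)
Conditions: Red-Al, THF, 0 °C → rt; then I2, −78 → 0 °C
Reagents that add atoms: iodine II
Why: Hydroxyl-directed trans-hydroalumination places aluminium on the distal alkyne carbon in a five-membered oxa-aluminacycle, and iodinolysis with retention should give the Z-iodide, which carries the future C4=C5 geometry.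

Step 7
Reactants: 13 (2Z)-3-iodobut-2-en-1-ol
Product: 14 (2Z)-3-iodobut-2-enal
Conditions: MnO2 (activated, excess), CH2Cl2, rt, dark; filtered and used at once
Reagents that add atoms: none
Why: Neutral heterogeneous allylic oxidation, which should not isomerise the Z-alkene.

Step 8
Reactants: 10 methyl (2S,6R)-2,6-dimethyl-4-oxo-6-(triethylsilyloxy)oct-7-ynoate; 14 (2Z)-3-iodobut-2-enal
Product: 16 methyl (2S,3S,6R)-3-[(1S,2Z)-1-hydroxy-3-iodobut-2-en-1-yl]-2,6-dimethyl-4-oxo-6-(triethylsilyloxy)oct-7-ynoate, via Z-boron enolate 15 (not isolated)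
Conditions: (Ipc)2BOTf [from (+)-α-pinene], iPr2NEt, CH2Cl2, −78 °C; 14, −78 → −20 °C; pH 7 buffer, MeOH, H2O2, 0 °C
Reagents that add atoms: none
Why: Paterson boron aldol: the ketone should enolise at C7 (C9 is neopentylic and the ester is not enolised by the boron triflate), the Z-enolate reacts through a chair transition state to the syn adduct, and the isopinocampheyl ligands choose the enolate face, so C6 and C7 are set together; any other stereoisomer would be a diastereomer and separable.

Step 9
Reactants: 16 methyl (2S,3S,6R)-3-[(1S,2Z)-1-hydroxy-3-iodobut-2-en-1-yl]-2,6-dimethyl-4-oxo-6-(triethylsilyloxy)oct-7-ynoate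
Product: 18 (3S,4R,5S)-4-[(1R,3R)-1-hydroxy-3-methyl-3-(triethylsilyloxy)pent-4-yn-1-yl]-5-[(1Z)-2-iodoprop-1-en-1-yl]-3-methyloxolan-2-one, via anti diol 17 (not isolated)
Conditions: Me4NBH(OAc)3, MeCN/AcOH (1:1), −30 °C; aq. Rochelle salt; then PPTS (10 mol%), toluene, 50 °C
Reagents that add atoms: none
Why: Evans–Saksena reduction: the C6 alkoxyborohydride delivers hydride intramolecularly to C8 and should give the 1,3-anti diol (C8 R); on mild acid only the C6 hydroxyl lactonises, because the 6,12-olide is all-trans whereas the 8,12-olide would be all-cis.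

Step 10
Reactants: 18 (3S,4R,5S)-4-[(1R,3R)-1-hydroxy-3-methyl-3-(triethylsilyloxy)pent-4-yn-1-yl]-5-[(1Z)-2-iodoprop-1-en-1-yl]-3-methyloxolan-2-one; 19 angelic acid
Product: 20 (1R,3R)-1-[(2S,3R,4S)-2-[(1Z)-2-iodoprop-1-en-1-yl]-4-methyl-5-oxooxolan-3-yl]-3-methyl-3-(triethylsilyloxy)pent-4-yn-1-yl (2Z)-2-methylbut-2-enoate
Conditions: 19, 2,4,6-trichlorobenzoyl chloride, Et3N, toluene, rt; then 18, toluene, 80 °C
Reagents that add atoms: none
Why: Yamaguchi-type mixed-anhydride esterification run without DMAP, the variant that should keep the Z geometry of the angelate; only the secondary C8 hydroxyl is free, and the lactone and the tertiary silyl ether are inert.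

Step 11
Reactants: 20 (1R,3R)-1-[(2S,3R,4S)-2-[(1Z)-2-iodoprop-1-en-1-yl]-4-methyl-5-oxooxolan-3-yl]-3-methyl-3-(triethylsilyloxy)pent-4-yn-1-yl (2Z)-2-methylbut-2-enoate
Product: 21 (4Z,6R,7R,8R,10R,11S)-8-angeloyloxy-3-oxo-10-(triethylsilyloxy)germacr-4-en-1-yn-12,6-olide
Conditions: PdCl2(PPh3)2 (10 mol%), CuI (10 mol%), Et3N (5 equiv), CO (1 atm), THF, 40 °C, 20 added by syringe pump over 12 h (final 1 mM), degassed
Reagents that add atoms: carbon monoxide [C-]#[O+]
Why: Proposed new method: ring-closing form of the carbonylative Sonogashira coupling; zerovalent palladium inserts into the C4–I bond of 20 with retention, CO inserts to give the (Z)-acylpalladium iodide (divalent palladium), the copper acetylide of the C10 ethynyl group transmetalates, and reductive elimination joins C2 to C3, so that C3 and its oxygen come from carbon monoxide. The closest known reaction types are the carbonylative Sonogashira coupling of alkenyl and aryl iodides with tertiary ethynyl carbinols, which leads on to 2,2-dialkyl-3(2H)-furanones, and macrocycle-forming carbonylative Stille couplings. The only ring closed is the ten-membered carbocycle C1–C10, by C–C reductive elimination from an eleven-membered acyl(alkynyl)palladacycle. No stereocentre is formed: C6, C7, C8, C10 and C11 are already in place and the Z geometry of C4=C5 is that of the iodide. The step needs CO insertion before alkynyl transfer (secured by the CO atmosphere and by the strain of the nine-membered enyne that direct coupling would require) and ring closure before chain growth or alkyne dimerisation (secured by slow addition to 1 mM in degassed solvent, helped by the Z-alkene and the trans-lactone, which turn both chain ends to the same side). The angelate, the lactone and the silyl ether should be inert to these conditions.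

Step 12
Reactants: 21 (4Z,6R,7R,8R,10R,11S)-8-angeloyloxy-3-oxo-10-(triethylsilyloxy)germacr-4-en-1-yn-12,6-olide
Product: 24 (6R,7R,8R,10R,11S)-8-angeloyloxy-3,10-epoxy-1-oxogermacra-2,4Z-dien-12,6-olide (CNP0278264.1), via enaminone 22 (not isolated), via hydroxy diketone 23 (not isolated)
Conditions: Et2NH (5 equiv), EtOH, 0 °C → rt; then 2 M aq. HCl, THF, rt
Reagents that add atoms: water O
Why: Known conversion of 4-hydroxyalk-2-ynones into 3(2H)-furanones: diethylamine adds to C1 (β to the C3 ketone), acid hydrolysis of the enaminone and of the silyl ether gives the α'-hydroxy 1,3-diketone, and the C10 hydroxyl closes ring A by 5-exo-trig addition to C3=O and loss of water; no stereocentre is involved.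

**Compound list**

1 | (2E)-3-methylpent-2-en-4-yn-1-ol | C#C/C(C)=C/CO | starting material
2 | [(2S,3S)-3-ethynyl-3-methyloxiran-2-yl]methanol | OC[C@@H]1O[C@@]1(C)C#C | intermediate
3 | (3R)-3-methylpent-4-yne-1,3-diol | OCC[C@@](C)(O)C#C | intermediate
4 | (3R)-3-hydroxy-3-methylpent-4-ynoic acid | OC(=O)C[C@@](C)(O)C#C | intermediate
5 | triethylsilyl (3R)-3-methyl-3-(triethylsilyloxy)pent-4-ynoate (not isolated) | CC[Si](CC)(CC)OC(=O)C[C@@](C)(O[Si](CC)(CC)CC)C#C | intermediate
6 | (3R)-3-methyl-3-(triethylsilyloxy)pent-4-ynoic acid | OC(=O)C[C@@](C)(O[Si](CC)(CC)CC)C#C | intermediate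
7 | methyl (2R)-3-bromo-2-methylpropanoate | COC(=O)[C@@H](C)CBr | starting material
8 | (3R)-3-methyl-3-(triethylsilyloxy)pent-4-ynoyl chloride (not isolated) | ClC(=O)C[C@@](C)(O[Si](CC)(CC)CC)C#C | intermediate
9 | [(2R)-3-methoxy-2-methyl-3-oxopropyl]zinc bromide (not isolated) | COC(=O)[C@@H](C)C[Zn]Br | intermediate
10 | methyl (2S,6R)-2,6-dimethyl-4-oxo-6-(triethylsilyloxy)oct-7-ynoate | COC(=O)[C@@H](C)CC(=O)C[C@@](C)(O[Si](CC)(CC)CC)C#C | intermediate
11 | but-2-yn-1-ol | CC#CCO | starting material
12 | sodium 2,2-bis(2-methoxyethoxy)-3-methyl-2,5-dihydro-1,2-oxaluminol-2-uide (cyclic alkenylaluminate, not isolated) | CC1=CCO[Al-]1(OCCOC)OCCOC.[Na+] | intermediate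
13 | (2Z)-3-iodobut-2-en-1-ol | C/C(I)=C/CO | intermediate
14 | (2Z)-3-iodobut-2-enal | C/C(I)=C/C=O | intermediate
15 | methyl (2S,3Z,6R)-4-[bis(isopinocampheyl)boranyloxy]-2,6-dimethyl-6-(triethylsilyloxy)oct-3-en-7-ynoate, the Z-enol borinate of 10 with ligands from (+)-α-pinene (not isolated) | COC(=O)[C@@H](C)/C=C(/C[C@@](C)(O[Si](CC)(CC)CC)C#C)OB([C@@H]1C[C@@H]2C[C@H]([C@H]1C)C2(C)C)[C@@H]1C[C@@H]2C[C@H]([C@H]1C)C2(C)C | intermediate
16 | methyl (2S,3S,6R)-3-[(1S,2Z)-1-hydroxy-3-iodobut-2-en-1-yl]-2,6-dimethyl-4-oxo-6-(triethylsilyloxy)oct-7-ynoate | COC(=O)[C@@H](C)[C@@H]([C@H](O)/C=C(/C)I)C(=O)C[C@@](C)(O[Si](CC)(CC)CC)C#C | intermediate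
17 | methyl (2S,3R,4R,6R)-4-hydroxy-3-[(1S,2Z)-1-hydroxy-3-iodobut-2-en-1-yl]-2,6-dimethyl-6-(triethylsilyloxy)oct-7-ynoate (not isolated) | COC(=O)[C@@H](C)[C@@H]([C@H](O)/C=C(/C)I)[C@H](O)C[C@@](C)(O[Si](CC)(CC)CC)C#C | intermediate
18 | (3S,4R,5S)-4-[(1R,3R)-1-hydroxy-3-methyl-3-(triethylsilyloxy)pent-4-yn-1-yl]-5-[(1Z)-2-iodoprop-1-en-1-yl]-3-methyloxolan-2-one | O[C@H](C[C@@](C)(O[Si](CC)(CC)CC)C#C)[C@H]1[C@H](C)C(=O)O[C@@H]1/C=C(/C)I | intermediate
19 | angelic acid, (2Z)-2-methylbut-2-enoic acid | C/C=C(/C)C(=O)O | starting material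
20 | (1R,3R)-1-[(2S,3R,4S)-2-[(1Z)-2-iodoprop-1-en-1-yl]-4-methyl-5-oxooxolan-3-yl]-3-methyl-3-(triethylsilyloxy)pent-4-yn-1-yl (2Z)-2-methylbut-2-enoate | C/C=C(/C)C(=O)O[C@H](C[C@@](C)(O[Si](CC)(CC)CC)C#C)[C@H]1[C@H](C)C(=O)O[C@@H]1/C=C(/C)I | intermediate
21 | (4Z,6R,7R,8R,10R,11S)-8-angeloyloxy-3-oxo-10-(triethylsilyloxy)germacr-4-en-1-yn-12,6-olide (ten-membered ynone, trans-fused lactone) | C/C=C(/C)C(=O)O[C@@H]1C[C@@](C)(O[Si](CC)(CC)CC)C#CC(=O)/C(C)=C\[C@H]2OC(=O)[C@@H](C)[C@@H]21 | intermediate
22 | (4Z,6R,7R,8R,10R,11S)-8-angeloyloxy-1-(diethylamino)-3-oxo-10-(triethylsilyloxy)germacra-1,4-dien-12,6-olide (not isolated) | C/C=C(/C)C(=O)O[C@@H]1C[C@@](C)(O[Si](CC)(CC)CC)C(N(CC)CC)=CC(=O)/C(C)=C\[C@H]2OC(=O)[C@@H](C)[C@@H]21 | intermediate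
23 | (4Z,6R,7R,8R,10R,11S)-8-angeloyloxy-10-hydroxy-1,3-dioxogermacr-4-en-12,6-olide (not isolated) | C/C=C(/C)C(=O)O[C@@H]1C[C@@](C)(O)C(=O)CC(=O)/C(C)=C\[C@H]2OC(=O)[C@@H](C)[C@@H]21 | intermediate
24 | (6R,7R,8R,10R,11S)-8-angeloyloxy-3,10-epoxy-1-oxogermacra-2,4Z-dien-12,6-olide (CNP0278264.1) | C/C=C(/C)C(=O)O[C@@H]1C[C@@]2(C)OC(=CC2=O)/C(C)=C\[C@H]2OC(=O)[C@@H](C)[C@@H]21 | target

**Step count and risks**

Total steps: 12. Longest linear sequence: 10 (steps 1–5 and 8–12).

Steps most likely to fail:

1. Step 11 (Proposed new method). The acylpalladium species may be trapped by a second molecule to give oligomeric ynones, or the copper acetylide may dimerise before the ring closes. The fallback uses known chemistry and sets out from 20: the alkyne is stannylated with Bu3SnOMe (toluene, 60 °C) to the alkynylstannane F1, and the ring is closed by a carbonylative Stille coupling (Pd2(dba)3, AsPh3, CO 1 atm, DMF/THF, 50 °C, slow addition). This coupling is established for macrocycle closure and needs neither copper nor amine; it comes back to the route at 21.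

2. Step 10. The hindered C8 hydroxyl may acylate slowly, and the activated angelate may isomerise to the tiglate. The fallback sets out from 18: the alcohol is esterified with 2-[bis(2,2,2-trifluoroethoxy)phosphoryl]propanoic acid (DCC, DMAP cat., CH2Cl2) to the phosphonate ester F2. The Z-2-methylbut-2-enoate is then built on the ester by a Still–Gennari olefination with acetaldehyde (KHMDS, 18-crown-6, THF, −78 °C); it comes back at 20.

3. Step 12. Amine addition may be slow next to the silylated quaternary carbon, or the amine may attack the esters before the ynone is consumed. The fallback sets out from 21: the silyl ether is removed first (HF·pyridine, THF, 0 °C) to the hydroxy ynone F3. F3 is then isomerised to the furanone by gold-catalysed hydration–cyclisation ((Ph3P)AuCl/AgOTf, wet toluene, rt), the known route from γ-hydroxyalkynones to 3(2H)-furanones; it comes back at 24.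

**Further compounds**

F1 | step 11 | (1R,3R)-1-[(2S,3R,4S)-2-[(1Z)-2-iodoprop-1-en-1-yl]-4-methyl-5-oxooxolan-3-yl]-3-methyl-3-(triethylsilyloxy)-5-(tributylstannyl)pent-4-yn-1-yl (2Z)-2-methylbut-2-enoate | C/C=C(/C)C(=O)O[C@H](C[C@@](C)(O[Si](CC)(CC)CC)C#C[Sn](CCCC)(CCCC)CCCC)[C@H]1[C@H](C)C(=O)O[C@@H]1/C=C(/C)I
F2 | step 10 | (1R,3R)-1-[(2S,3R,4S)-2-[(1Z)-2-iodoprop-1-en-1-yl]-4-methyl-5-oxooxolan-3-yl]-3-methyl-3-(triethylsilyloxy)pent-4-yn-1-yl 2-[bis(2,2,2-trifluoroethoxy)phosphoryl]propanoate | CC(P(=O)(OCC(F)(F)F)OCC(F)(F)F)C(=O)O[C@H](C[C@@](C)(O[Si](CC)(CC)CC)C#C)[C@H]1[C@H](C)C(=O)O[C@@H]1/C=C(/C)I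
F3 | step 12 | (4Z,6R,7R,8R,10R,11S)-8-angeloyloxy-10-hydroxy-3-oxogermacr-4-en-1-yn-12,6-olide | C/C=C(/C)C(=O)O[C@@H]1C[C@@](C)(O)C#CC(=O)/C(C)=C\[C@H]2OC(=O)[C@@H](C)[C@@H]21
A1 | direct plan | {(2R)-5-[(1Z)-1-((2R)-4-(bromomethyl)-5-oxo-2,5-dihydrofuran-2-yl)prop-1-en-2-yl]-2-methyl-3-oxo-2,3-dihydrofuran-2-yl}acetaldehyde | O=CC[C@@]1(C)OC(=CC1=O)/C(C)=C\[C@H]1OC(=O)C(CBr)=C1
A2 | direct plan | (6R,7R,8S,10R)-8-hydroxy-3,10-epoxy-1-oxogermacra-2,4Z,11(13)-trien-12,6-olide | O[C@H]1C[C@@]2(C)OC(=CC2=O)/C(C)=C\[C@H]2OC(=O)C(=C)[C@@H]21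
A3 | direct plan | (6R,7R,8S,10R,11S)-8-hydroxy-3,10-epoxy-1-oxogermacra-2,4Z-dien-12,6-olide | O[C@H]1C[C@@]2(C)OC(=CC2=O)/C(C)=C\[C@H]2OC(=O)[C@@H](C)[C@@H]21
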